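## Structural features

Wailupemycin H consists of two 4-hydroxy-2-pyrones, ring A and ring B, joined C3 to C3 through one methylene carbon. Ring A carries at C6 the C4 methine of an 8-hydroxy-3-hydroxy-3-phenyl-1-tetralone. Ring B carries at C6 the C1 position of a 4,5-dihydroxy-2-phenylnaphthalene, which is the dehydrated, aromatised counterpart of that tetralone, so the molecule is a hetero-dimer of two nearly identical halves. The only stereocentres are the contiguous pair C3 (tertiary carbinol bearing phenyl, R) and C4 (methine bearing ring A, S) of the tetralone, with the C3 hydroxyl and ring A cis. The tetralone is a β-hydroxy ketone that can undergo retro-aldol cleavage or lose water and aromatise, and its C4–H (benzylic and vinylogously α to the ring A lactone carbonyl) can epimerise. The hydroxypyrones are acidic and ambident, the peri-dioxygenated naphthalene is electron-rich, and the ring B–naphthalene bond is flanked by a phenyl group and a peri hydrogen. The real difficulty is to bridge two almost equally nucleophilic pyrone C3 positions unsymmetrically and to raise the labile stereogenic aldol unit late. The key step exploits the chain C2(ring A)–C3(ring A)–CH2–C3(ring B)–C2(ring B), which is the five-carbon skeleton of a glutaric diester with the bridge as its central carbon. Acylating its two α-carbons with two different alkynoyl units fixes the hetero-linkage before either pyrone exists.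

## Logic of the disconnections

**31 ⇒ 30.** Five O–benzyl bonds are cut (three phenols, two pyrone hydroxyls). One protecting group removable under neutral conditions is chosen because the β-hydroxy ketone of 31 dehydrates under acid or base. The gain is a set of non-acidic, lipophilic intermediates. The forward step must cleave five ethers without reducing the aryl ketone, the tertiary benzylic carbinol or the pyrones.

**30 ⇒ 29.** The C2–C3 bond of the tetralone is cut (aldol). This removes the carbocycle and both stereocentres at once and leaves C4 as a freely epimerising methine, so no stereochemistry has to be carried earlier. The forward step must select one face of the benzoyl carbonyl, let C4 equilibrate faster than the ring closes, and stop before dehydration.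

**29 ⇒ 27.** The C3–C4 bond (methine to benzoyl carbon) is cut and the acetyl group is retraced to an enol ether. The methine carbon is benzylic and γ to the lactone carbonyl of ring A, hence the most acidic C–H of 27. The gain is the loss of the benzoyl unit and of an enolisable ketone. The forward step needs C-acylation at the exocyclic carbon only, once, with the acetyl group still masked.

**27 ⇒ 26 ⇒ 25.** The aryl–acetyl bond (C8a–C1) is cut back to an aryl bromide and an acetyl-anion equivalent, then the two pyrone O–benzyl bonds are cut. The bromide is an inert placeholder through all carbanion chemistry of its fragment. The demands are oxidative addition at a di-ortho-substituted bromide and O4-selective alkylation of ambident hydroxypyrones.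

**25 ⇒ 24.** The O1–C6 bonds of ring A and ring B are cut. Each pyrone is an ynone β-keto tert-butyl ester in disguise, so both heterocycles fall back to one acyclic chain. The forward step needs 6-endo-dig O-attack at two different alkynes, one hindered, with loss of the tert-butyl groups as alkene.

**24 ⇒ 22 + 14 + 21.** The C3–C4 bonds of both future pyrones (acyl carbon to α-carbon) are cut. This gives three fragments of comparable size and fixes the unsymmetrical bridge by construction. The forward step needs two successive mono-acylations of 22 by different acid chlorides, 1,2-addition to ynoyl chlorides, and survival of the skipped alkyne of 21.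

**14 ⇒ 13 ⇒ 12 ⇒ 11.** The C–Cl bond, the alkyne–carboxyl bond and the naphthyl–alkyne bond are cut in turn. This leads to an aryl iodide, a two-carbon alkyne unit and a one-carbon electrophile. The demand is a cross-coupling at a position flanked by phenyl and a peri hydrogen, hence iodide.

**11 ⇒ 10 ⇒ 9.** The O–benzyl bond and then the C4–I bond are cut. Iodination is placed on the free naphthol so that the hydroxyl steers the electrophile into its own ring. The demand is para over ortho substitution.

**9 ⇒ 5 + 6.** Three bonds of the new ring are cut: aryne carbon to the central carbon of 6, aryne carbon to the acetyl carbon of 6, and the aldol bond C2–C3 of the naphthol. A whole naphthalene ring with the correct 1,3,8-pattern comes from a diketone and an aryne. The demands are distal attack on the alkoxy-aryne and migration of the acetyl, not the benzoyl, group.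

**5 ⇒ 2 ⇒ 1.** The C–Si and O–S bonds, then one O–benzyl bond, are cut. The demand is mono-etherification of a symmetrical diol.

**21 ⇒ 20 ⇒ 19 ⇒ 18 ⇒ 17 ⇒ 16 ⇒ 15.** The C–Cl bond, the alkyne–carboxyl bond, the benzyl–alkyne bond, the C–Br bond, the alcohol oxidation level and the O–benzyl bond are cut in turn. Every step is a standard functional-group change. The demand is that the aryl bromide and the base-sensitive propargyl–aryl unit are respected.

## Other disconnections considered

**Alternative 1:** The cut removes every C–C bond of the tetralone–pyrone half at once, back to a benzoyl-primed linear chain of eight acyl units bound as thioesters.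
- **Forward key step:** a reconstituted aromatic polyketide synthase (ketosynthase with chain-length factor, acyl carrier protein, ketoreductase, starter ligase, acyl transferase) would perform seven Claisen condensations and one ketone reduction. The chain would then close the phenol ring (C8a–C4a), the tetralone ring (C3–C4) and the lactone (O1–C2 of ring A) to give A1.
- **In favour:** one aqueous operation, no protecting groups, and the natural configuration at both centres from the folding of the chain. Dehydration of part of A1 would also supply the naphthalene half A2.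
- **Against here:** A1 lacks the bridge. Crossing A1 with A2 through a one-carbon electrophile would give both symmetrical dimers beside 31, because the two pyrone C3 positions are equally nucleophilic. Five purified proteins, stoichiometric cofactors, high dilution and shunt folding limit throughput.
- **Comparison:** on step economy and on stereocontrol without any chiral reagent this alternative is better than the chosen plan. On structure it leaves the hetero-bridge unsolved, which the chosen plan settles by construction. On mechanism it depends on enzyme templating, whereas the chosen plan uses ordinary reagents and scales.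

**Alternative 2:** The cut removes both bonds from the benzo ring to the carbocycle (C4–C4a and C1–C8a), leaving aryne 7 and the open-chain ester A4, whose carbinol centre would come from esterase desymmetrisation of a prochiral diester.
- **Forward key step:** a lithium amide base would form the dienolate of A4 at the CH2 next to ring A. Its exocyclic carbon would add to 7 (released by a Grignard reagent) at the carbon meta to the benzyloxy group, and the aryl anion would close onto the methyl ester to give A3.
- **In favour:** the route is convergent and forms ring and ketone in one step with matched aryne regiochemistry. The carbinol centre rests on an enzymatic desymmetrisation, a more dependable source of absolute configuration than the organocatalytic aldol of the chosen plan; on this point the alternative is better.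
- **Against here:** the carbanion is β to a silyloxy leaving group (elimination) and next to a fully substituted carbon. The dienolate can also react through ring positions or oxygen. C4 depends on 1,2-induction or later equilibration. A3 is again only a monomer with a free ring A C3, so the bridge and the whole ring B half remain, plus a silyl ether removal.
- **Comparison:** structurally the two plans are equal in closing the tetralone late on a finished pyrone. Mechanistically a polar aryne annulation replaces a catalytic aldol. For the whole target the alternative is longer, and it does not solve the unsymmetrical bridge.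

**Alternative 3:** The cut is at C3–C4, retraced through a [3,3] shift to the C1–O bond of lactone A6.
- **Forward key step:** enolisation and O-silylation of A6 would give a cyclic ketene acetal. It would rearrange through a ring-enforced boat transition state (Ireland–Claisen), forming C4–C3, breaking C1–O, and leaving the C1=C2 alkene and a carboxyl group on C4, to give A5.
- **In favour:** the shift is concerted and suprafacial, so one easily set carbinol centre is copied onto both C3 and C4, with the relative configuration fixed by alkene geometry. This is more predictable than the equilibration-dependent C4 of the chosen plan; on this point the alternative is better. The congested C3–C4 bond is also made intramolecularly.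
- **Against here:** A6 needs a geometrically pure (E)-enol ether and a benzylic, allylic lactone C–O bond that ionises easily. A5 still needs the carboxyl grown into ring A, regioselective oxidation of the alkene to the C1 ketone, removal of an ether from a tertiary benzylic carbinol, and then the bridge and the second half.
- **Comparison:** stereochemical transfer is more secure than in the chosen plan. Step economy is clearly worse, and the bridge problem is untouched.

Key step: step 15

Remark: the methine carbons of 23, 24, 28 and 29 are enolisable and are written without configuration; 14 and 21 are used as crude concentrates.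
Remark: in step 20 the quinine-derived primary amine is written; its quinidine-derived pseudo-enantiomer takes its place if the sense of induction at C3 proves opposite.

## Route

Step 1
Reactants: 1 2-iodobenzene-1,3-diol (2-iodoresorcinol)
Product: 2 3-(benzyloxy)-2-iodophenol
Conditions: BnBr (1.0 equiv), K2CO3, acetone, 50 °C
Reagents that add atoms: benzyl bromide, BrCc1ccccc1
Why: Williamson etherification; one equivalent of halide on the symmetrical diol should give the mono-ether beside separable diether and recovered 1.

Step 2
Reactants: 2 3-(benzyloxy)-2-iodophenol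
Product: 5 3-(benzyloxy)-2-(trimethylsilyl)phenyl trifluoromethanesulfonate, via [3-(benzyloxy)-2-iodophenoxy]trimethylsilane 3 (not isolated), via lithium 3-(benzyloxy)-2-(trimethylsilyl)phenolate 4 (not isolated)
Conditions: (Me3Si)2NH, THF, 70 °C, evaporation; n-BuLi, THF, −100 °C; Tf2O, −100 °C → rt
Reagents that add atoms: hexamethyldisilazane, C[Si](C)(C)N[Si](C)(C)C; trifluoromethanesulfonic anhydride, O=S(=O)(OS(=O)(=O)C(F)(F)F)C(F)(F)F
Why: O-silylation, iodine–lithium exchange and anionic 1,3 O→C silyl migration (retro-Brook rearrangement) give phenolate 4, which is O-triflated; this is the standard one-flask entry to 2-silylaryl triflates from 2-halophenols.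

Step 3
Reactants: 5 3-(benzyloxy)-2-(trimethylsilyl)phenyl trifluoromethanesulfonate; 6 1-phenylbutane-1,3-dione
Product: 9 8-(benzyloxy)-3-phenylnaphthalen-1-ol, via 3-(benzyloxy)benzyne 7 (not isolated), via 2-[2-acetyl-3-(benzyloxy)phenyl]-1-phenylethan-1-one 8 (not isolated)
Conditions: CsF, MeCN, 80 °C; then K2CO3, MeOH, 60 °C
Reagents that add atoms: none
Why: Fluoride-induced 1,2-elimination releases aryne 7; the enolate carbon of 6 adds meta to the benzyloxy group, the aryl anion attacks the acetyl carbonyl and the four-membered alkoxide fragments (aryne σ-insertion, acyl-alkylation) to 8. Base then effects intramolecular aldol condensation of the acetyl methyl onto the benzoyl carbonyl and tautomerisation to 9; the other closure would need a four-membered ring.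

Step 4
Reactants: 9 8-(benzyloxy)-3-phenylnaphthalen-1-ol
Product: 10 8-(benzyloxy)-4-iodo-3-phenylnaphthalen-1-ol
Conditions: N-iodosuccinimide (1.0 equiv), MeCN, −20 → 0 °C, dark
Reagents that add atoms: N-iodosuccinimide, O=C1CCC(=O)N1I
Why: Electrophilic aromatic iodination; the free hydroxyl is the strongest donor, so substitution stays in its own ring and should go to C4 (para, naphthalene α-position), which is why iodination precedes the second benzylation.

Step 5
Reactants: 10 8-(benzyloxy)-4-iodo-3-phenylnaphthalen-1-ol
Product: 11 4,5-bis(benzyloxy)-1-iodo-2-phenylnaphthalene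
Conditions: BnBr, K2CO3, DMF, rt
Reagents that add atoms: benzyl bromide, BrCc1ccccc1
Why: Williamson etherification of the naphthol; carbonate in a dipolar solvent breaks the peri hydrogen bond.

Step 6
Reactants: 11 4,5-bis(benzyloxy)-1-iodo-2-phenylnaphthalene
Product: 12 {[4,5-bis(benzyloxy)-2-phenylnaphthalen-1-yl]ethynyl}trimethylsilane
Conditions: HC≡CSiMe3, PdCl2(PPh3)2 (5 mol %), CuI (10 mol %), Et3N/THF, 60 °C, sealed
Reagents that add atoms: ethynyltrimethylsilane, C#C[Si](C)(C)C
Why: Sonogashira coupling (oxidative addition of zerovalent palladium into C–I, transmetalation from the copper acetylide, reductive elimination); iodide is used because the position is flanked by phenyl and a peri hydrogen.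

Step 7
Reactants: 12 {[4,5-bis(benzyloxy)-2-phenylnaphthalen-1-yl]ethynyl}trimethylsilane
Product: 13 3-[4,5-bis(benzyloxy)-2-phenylnaphthalen-1-yl]prop-2-ynoic acid
Conditions: CsF, CO2 (1 atm), DMSO, rt; cold 1 M HCl
Reagents that add atoms: carbon dioxide, O=C=O
Why: Fluoride attacks silicon and the alkynyl nucleophile is trapped by CO2 (desilylative carboxylation of alkynylsilanes), which saves a separate desilylation and a strong base; cold acidification limits decarboxylation of the electron-rich arylpropiolic acid.

Step 8
Reactants: 13 3-[4,5-bis(benzyloxy)-2-phenylnaphthalen-1-yl]prop-2-ynoic acid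
Product: 14 3-[4,5-bis(benzyloxy)-2-phenylnaphthalen-1-yl]prop-2-ynoyl chloride
Conditions: 1-chloro-N,N,2-trimethylprop-1-en-1-amine, CH2Cl2, 0 °C → rt; evaporation
Reagents that add atoms: 1-chloro-N,N,2-trimethylprop-1-en-1-amine, CC(C)=C(Cl)N(C)C
Why: The α-chloroenamine converts the acid into the acid chloride under neutral conditions with an amide as the only by-product, so no HCl is present to add across the ynoyl unit.

Step 9
Reactants: 15 2-bromo-3-hydroxybenzaldehyde
Product: 16 3-(benzyloxy)-2-bromobenzaldehyde
Conditions: BnBr, K2CO3, DMF, rt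
Reagents that add atoms: benzyl bromide, BrCc1ccccc1
Why: Williamson etherification of the phenol; aldehyde and aryl bromide are untouched.

Step 10
Reactants: 16 3-(benzyloxy)-2-bromobenzaldehyde
Product: 17 [3-(benzyloxy)-2-bromophenyl]methanol
Conditions: NaBH4, MeOH/THF, 0 °C
Reagents that add atoms: none
Why: Hydride reduction of the aldehyde; aryl bromide and benzyl ether are inert.

Step 11
Reactants: 17 [3-(benzyloxy)-2-bromophenyl]methanol
Product: 18 1-(benzyloxy)-2-bromo-3-(bromomethyl)benzene
Conditions: PBr3, CH2Cl2, 0 °C
Reagents that add atoms: phosphorus tribromide, BrP(Br)Br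
Why: The benzylic alcohol is converted through its phosphite ester into the bromide by SN2 displacement.

Step 12
Reactants: 18 1-(benzyloxy)-2-bromo-3-(bromomethyl)benzene
Product: 19 1-(benzyloxy)-2-bromo-3-(prop-2-yn-1-yl)benzene
Conditions: HC≡CMgBr, CuBr·SMe2 (10 mol %), THF, 0 → 45 °C
Reagents that add atoms: ethynylmagnesium bromide, C#C[Mg]Br
Why: Copper-catalysed substitution of the benzylic bromide by the alkynyl Grignard reagent; an aryl bromide does not exchange with an alkynylmagnesium halide.

Step 13
Reactants: 19 1-(benzyloxy)-2-bromo-3-(prop-2-yn-1-yl)benzene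
Product: 20 4-[3-(benzyloxy)-2-bromophenyl]but-2-ynoic acid
Conditions: LiN(iPr)2 (1.05 equiv), THF, −78 °C; CO2; 1 M HCl, 0 °C
Reagents that add atoms: carbon dioxide, O=C=O
Why: The terminal alkyne is the most acidic site and an amide base avoids bromine–lithium exchange; the lithium acetylide is carboxylated, and the skipped alkyne is kept cold to prevent propargyl–allenyl isomerisation.

Step 14
Reactants: 20 4-[3-(benzyloxy)-2-bromophenyl]but-2-ynoic acid
Product: 21 4-[3-(benzyloxy)-2-bromophenyl]but-2-ynoyl chloride
Conditions: 1-chloro-N,N,2-trimethylprop-1-en-1-amine, CH2Cl2, 0 °C; evaporation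
Reagents that add atoms: 1-chloro-N,N,2-trimethylprop-1-en-1-amine, CC(C)=C(Cl)N(C)C
Why: Neutral acid chloride formation as in step 8; absence of base and HCl protects the acidic propargylic CH2.

Step 15
Reactants: 22 di-tert-butyl pentanedioate (di-tert-butyl glutarate); 14 3-[4,5-bis(benzyloxy)-2-phenylnaphthalen-1-yl]prop-2-ynoyl chloride; 21 4-[3-(benzyloxy)-2-bromophenyl]but-2-ynoyl chloride
Product: 24 di-tert-butyl 2-{3-[4,5-bis(benzyloxy)-2-phenylnaphthalen-1-yl]prop-2-ynoyl}-4-{4-[3-(benzyloxy)-2-bromophenyl]but-2-ynoyl}pentanedioate, via di-tert-butyl 2-{3-[4,5-bis(benzyloxy)-2-phenylnaphthalen-1-yl]prop-2-ynoyl}pentanedioate 23 (not isolated)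
Conditions: LiN(iPr)2 (2.05 equiv), THF, −78 °C; 14 (1.0 equiv), −78 °C; LiN(iPr)2 (1.05 equiv), −78 °C; cannulation into 21 (1.3 equiv), THF, −78 °C; AcOH, −78 °C
Reagents that add atoms: none
Why: Proposed new method: two equivalents of amide base convert 22 into its dilithium bis-enolate; one α-carbon adds to the carbonyl of 14 and expels chloride, and the new, far more acidic β-keto ester C–H is transferred to the second enolate, leaving the chelated lithium enolate of 23, which is inert to acid chloride at −78 °C. A third equivalent of base can only remove an α-proton of the untouched ester (the propynoyl arm has no γ-hydrogen), and this more basic carbon is acylated when the dianion is run into 21. The closest known reactions are the C-acylation of lithium ester enolates by acid chlorides and the reaction of β-keto ester dianions at their less stabilised carbanion; the unsymmetrical one-flask double version on a glutarate is the untested part. No ring closes, and the two new methine centres are enolised and irrelevant because both become sp2 C3 atoms of the pyrones. Mono-acylation at each α-carbon is secured by the acidity gradient and 1:1 stoichiometry. 1,2- over 1,4-addition is secured by the hard lithium enolate, the very electrophilic acyl chloride and −78 °C. The skipped arylbutynoyl unit is protected by introducing 21 last, by inverse addition (21 never meets excess base, the product never meets unreacted dianion) and by the cold acetic acid quench.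

Step 16
Reactants: 24 di-tert-butyl 2,4-diacylpentanedioate
Product: 25 6-{[3-(benzyloxy)-2-bromophenyl]methyl}-3-({6-[4,5-bis(benzyloxy)-2-phenylnaphthalen-1-yl]-4-hydroxy-2-oxo-2H-pyran-3-yl}methyl)-4-hydroxy-2H-pyran-2-one
Conditions: [(Ph3P)AuNTf2] (5 mol %), CH2Cl2/MeNO2/AcOH, rt
Reagents that add atoms: none
Why: Cationic monovalent gold activates each alkyne for 6-endo-dig attack of the tert-butyl ester carbonyl oxygen on the distal alkyne carbon; loss of 2-methylpropene, protodeauration and enolisation give the 4-hydroxy-2-pyrones (known cycloisomerisation of tert-butyl 3-oxoalk-4-ynoates, here at both arms). O-attack through a six-membered transition state should outrun attack by the neighbouring phenyl ring and isomerisation of the skipped alkyne.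

Step 17
Reactants: 25 bis(4-hydroxy-2-pyrone)
Product: 26 4-(benzyloxy)-6-{[3-(benzyloxy)-2-bromophenyl]methyl}-3-({4-(benzyloxy)-6-[4,5-bis(benzyloxy)-2-phenylnaphthalen-1-yl]-2-oxo-2H-pyran-3-yl}methyl)-2H-pyran-2-one
Conditions: BnOH, PPh3, diisopropyl azodicarboxylate, THF, 0 °C → rt
Reagents that add atoms: benzyl alcohol, OCc1ccccc1
Why: Mitsunobu etherification; the acidic hydroxypyrones (pKa about 5) protonate the betaine and their O4 oxygen displaces the oxyphosphonium of benzyl alcohol, which should favour O4-alkylation over the C3 or O2 alkylation possible with benzyl halides.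

Step 18
Reactants: 26 bis(4-benzyloxy-2-pyrone) aryl bromide
Product: 27 4-(benzyloxy)-6-{[3-(benzyloxy)-2-(1-ethoxyethenyl)phenyl]methyl}-3-({4-(benzyloxy)-6-[4,5-bis(benzyloxy)-2-phenylnaphthalen-1-yl]-2-oxo-2H-pyran-3-yl}methyl)-2H-pyran-2-one
Conditions: Bu3Sn–C(OEt)=CH2, Pd(PPh3)4 (10 mol %), toluene, 100 °C; Et3N-deactivated silica
Reagents that add atoms: tributyl(1-ethoxyethenyl)stannane, CCCC[Sn](CCCC)(CCCC)C(=C)OCC
Why: Stille coupling of the aryl bromide installs a masked acetyl group; the enol ether is kept so that no enolisable methyl ketone is present in step 19, and the coupling is run before benzoylation so that palladium never meets the acidic, more hindered methine.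

Step 19
Reactants: 27 aryl 1-ethoxyethenyl bis(pyrone)
Product: 29 6-{1-[2-acetyl-3-(benzyloxy)phenyl]-2-oxo-2-phenylethyl}-4-(benzyloxy)-3-({4-(benzyloxy)-6-[4,5-bis(benzyloxy)-2-phenylnaphthalen-1-yl]-2-oxo-2H-pyran-3-yl}methyl)-2H-pyran-2-one, via the 1-ethoxyethenyl phenyl ketone 28 (not isolated)
Conditions: LiN(SiMe3)2 (2.2 equiv), THF, −78 °C; PhC(O)N(OMe)Me, −78 → 0 °C; then 1 M HCl, THF, 0 °C
Reagents that add atoms: N-methoxy-N-methylbenzamide, CON(C)C(=O)c1ccccc1; water, O
Why: The CH2 between ring A and the arene is benzylic and vinylogously α to the lactone carbonyl, hence the most acidic C–H; its lithium dienolate reacts at the exocyclic carbon with the N-methoxy-N-methylamide, and the chelated tetrahedral adduct prevents over-acylation (vinylogous Claisen-type C-acylation). Dilute acid collapses the adduct to 28 and hydrolyses the enol ether to the methyl ketone of 29 in the same operation.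

Step 20
Reactants: 29 acetyl benzoyl diketone
Product: 30 4-(benzyloxy)-6-[(1S,2R)-5-(benzyloxy)-2-hydroxy-4-oxo-2-phenyl-1,2,3,4-tetrahydronaphthalen-1-yl]-3-({4-(benzyloxy)-6-[4,5-bis(benzyloxy)-2-phenylnaphthalen-1-yl]-2-oxo-2H-pyran-3-yl}methyl)-2H-pyran-2-one [(3R,4S) in tetralone numbering; 3-OH and ring A cis]
Conditions: 9-amino-9-deoxy-epi-quinine [(8α,9S)-6′-methoxycinchonan-9-amine] (20 mol %), 2-fluorobenzoic acid (40 mol %), toluene, rt
Reagents that add atoms: none
Why: Intramolecular amine-catalysed aldol addition (Hajos–Parrish type, 6-enolendo): the primary amine forms the enamine of the methyl ketone, and the protonated quinuclidine hydrogen-bonds to the benzoyl carbonyl and selects its face, which sets C3 (R). The C4 epimers of 29 interconvert through the enol and the transition state with ring A anti to the acceptor phenyl is less crowded, so C4 (S) should follow by dynamic kinetic resolution; weak acid and room temperature keep the aldol from dehydrating.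

Step 21
Reactants: 30 penta-O-benzyl wailupemycin H
Product: 31 wailupemycin H, 6-[(1S,2R)-2,5-dihydroxy-4-oxo-2-phenyl-1,2,3,4-tetrahydronaphthalen-1-yl]-3-{[6-(4,5-dihydroxy-2-phenylnaphthalen-1-yl)-4-hydroxy-2-oxo-2H-pyran-3-yl]methyl}-4-hydroxy-2H-pyran-2-one
Conditions: H2 (1 atm), Pd/C, EtOAc/MeOH, rt
Reagents that add atoms: none
Why: Hydrogenolysis of all five benzyl ethers on palladium under neutral conditions, which the β-hydroxy ketone tolerates; the aryl ketone, the tertiary benzylic alcohol and the pyrones are reduced much more slowly, so the reaction is stopped at complete debenzylation and neither stereocentre is touched.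

## Compound list

1 | 2-iodobenzene-1,3-diol | Oc1cccc(O)c1I | starting material
2 | 3-(benzyloxy)-2-iodophenol | Oc1cccc(OCc2ccccc2)c1I | intermediate
3 | [3-(benzyloxy)-2-iodophenoxy]trimethylsilane | C[Si](C)(C)Oc1cccc(OCc2ccccc2)c1I | intermediate
4 | lithium 3-(benzyloxy)-2-(trimethylsilyl)phenolate | [Li+].[O-]c1cccc(OCc2ccccc2)c1[Si](C)(C)C | intermediate
5 | 3-(benzyloxy)-2-(trimethylsilyl)phenyl trifluoromethanesulfonate | C[Si](C)(C)c1c(OCc2ccccc2)cccc1OS(=O)(=O)C(F)(F)F | intermediate
6 | 1-phenylbutane-1,3-dione | CC(=O)CC(=O)c1ccccc1 | starting material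
7 | 3-(benzyloxy)benzyne | C1#CC(OCc2ccccc2)=CC=C1 | intermediate
8 | 2-[2-acetyl-3-(benzyloxy)phenyl]-1-phenylethan-1-one | CC(=O)c1c(OCc2ccccc2)cccc1CC(=O)c1ccccc1 | intermediate
9 | 8-(benzyloxy)-3-phenylnaphthalen-1-ol | Oc1cc(-c2ccccc2)cc2cccc(OCc3ccccc3)c12 | intermediate
10 | 8-(benzyloxy)-4-iodo-3-phenylnaphthalen-1-ol | Oc1cc(-c2ccccc2)c(I)c2cccc(OCc3ccccc3)c12 | intermediate
11 | 4,5-bis(benzyloxy)-1-iodo-2-phenylnaphthalene | Ic1c(-c2ccccc2)cc(OCc2ccccc2)c2c(OCc3ccccc3)cccc12 | intermediate
12 | {[4,5-bis(benzyloxy)-2-phenylnaphthalen-1-yl]ethynyl}trimethylsilane | C[Si](C)(C)C#Cc1c(-c2ccccc2)cc(OCc2ccccc2)c2c(OCc3ccccc3)cccc12 | intermediate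
13 | 3-[4,5-bis(benzyloxy)-2-phenylnaphthalen-1-yl]prop-2-ynoic acid | OC(=O)C#Cc1c(-c2ccccc2)cc(OCc2ccccc2)c2c(OCc3ccccc3)cccc12 | intermediate
14 | 3-[4,5-bis(benzyloxy)-2-phenylnaphthalen-1-yl]prop-2-ynoyl chloride | O=C(Cl)C#Cc1c(-c2ccccc2)cc(OCc2ccccc2)c2c(OCc3ccccc3)cccc12 | intermediate
15 | 2-bromo-3-hydroxybenzaldehyde | O=Cc1cccc(O)c1Br | starting material
16 | 3-(benzyloxy)-2-bromobenzaldehyde | O=Cc1cccc(OCc2ccccc2)c1Br | intermediate
17 | [3-(benzyloxy)-2-bromophenyl]methanol | OCc1cccc(OCc2ccccc2)c1Br | intermediate
18 | 1-(benzyloxy)-2-bromo-3-(bromomethyl)benzene | BrCc1cccc(OCc2ccccc2)c1Br | intermediate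
19 | 1-(benzyloxy)-2-bromo-3-(prop-2-yn-1-yl)benzene | C#CCc1cccc(OCc2ccccc2)c1Br | intermediate
20 | 4-[3-(benzyloxy)-2-bromophenyl]but-2-ynoic acid | OC(=O)C#CCc1cccc(OCc2ccccc2)c1Br | intermediate
21 | 4-[3-(benzyloxy)-2-bromophenyl]but-2-ynoyl chloride | O=C(Cl)C#CCc1cccc(OCc2ccccc2)c1Br | intermediate
22 | di-tert-butyl pentanedioate | CC(C)(C)OC(=O)CCCC(=O)OC(C)(C)C | starting material
23 | di-tert-butyl 2-{3-[4,5-bis(benzyloxy)-2-phenylnaphthalen-1-yl]prop-2-ynoyl}pentanedioate (enolisable, no defined configuration) | CC(C)(C)OC(=O)CCC(C(=O)OC(C)(C)C)C(=O)C#Cc1c(-c2ccccc2)cc(OCc2ccccc2)c2c(OCc3ccccc3)cccc12 | intermediate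
24 | di-tert-butyl 2-{3-[4,5-bis(benzyloxy)-2-phenylnaphthalen-1-yl]prop-2-ynoyl}-4-{4-[3-(benzyloxy)-2-bromophenyl]but-2-ynoyl}pentanedioate (enolisable, no defined configuration) | CC(C)(C)OC(=O)C(CC(C(=O)OC(C)(C)C)C(=O)C#Cc1c(-c2ccccc2)cc(OCc2ccccc2)c2c(OCc3ccccc3)cccc12)C(=O)C#CCc1cccc(OCc2ccccc2)c1Br | intermediate
25 | 6-{[3-(benzyloxy)-2-bromophenyl]methyl}-3-({6-[4,5-bis(benzyloxy)-2-phenylnaphthalen-1-yl]-4-hydroxy-2-oxo-2H-pyran-3-yl}methyl)-4-hydroxy-2H-pyran-2-one | O=c1oc(Cc2cccc(OCc3ccccc3)c2Br)cc(O)c1Cc1c(O)cc(-c2c(-c3ccccc3)cc(OCc3ccccc3)c3c(OCc4ccccc4)cccc23)oc1=O | intermediate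
26 | 4-(benzyloxy)-6-{[3-(benzyloxy)-2-bromophenyl]methyl}-3-({4-(benzyloxy)-6-[4,5-bis(benzyloxy)-2-phenylnaphthalen-1-yl]-2-oxo-2H-pyran-3-yl}methyl)-2H-pyran-2-one | O=c1oc(Cc2cccc(OCc3ccccc3)c2Br)cc(OCc2ccccc2)c1Cc1c(OCc2ccccc2)cc(-c2c(-c3ccccc3)cc(OCc3ccccc3)c3c(OCc4ccccc4)cccc23)oc1=O | intermediate
27 | 4-(benzyloxy)-6-{[3-(benzyloxy)-2-(1-ethoxyethenyl)phenyl]methyl}-3-({4-(benzyloxy)-6-[4,5-bis(benzyloxy)-2-phenylnaphthalen-1-yl]-2-oxo-2H-pyran-3-yl}methyl)-2H-pyran-2-one | O=c1oc(Cc2cccc(OCc3ccccc3)c2C(=C)OCC)cc(OCc2ccccc2)c1Cc1c(OCc2ccccc2)cc(-c2c(-c3ccccc3)cc(OCc3ccccc3)c3c(OCc4ccccc4)cccc23)oc1=O | intermediate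
28 | 4-(benzyloxy)-6-{1-[3-(benzyloxy)-2-(1-ethoxyethenyl)phenyl]-2-oxo-2-phenylethyl}-3-({4-(benzyloxy)-6-[4,5-bis(benzyloxy)-2-phenylnaphthalen-1-yl]-2-oxo-2H-pyran-3-yl}methyl)-2H-pyran-2-one (labile methine, no defined configuration) | O=c1oc(C(C(=O)c2ccccc2)c2cccc(OCc3ccccc3)c2C(=C)OCC)cc(OCc2ccccc2)c1Cc1c(OCc2ccccc2)cc(-c2c(-c3ccccc3)cc(OCc3ccccc3)c3c(OCc4ccccc4)cccc23)oc1=O | intermediate
29 | 6-{1-[2-acetyl-3-(benzyloxy)phenyl]-2-oxo-2-phenylethyl}-4-(benzyloxy)-3-({4-(benzyloxy)-6-[4,5-bis(benzyloxy)-2-phenylnaphthalen-1-yl]-2-oxo-2H-pyran-3-yl}methyl)-2H-pyran-2-one (labile methine, no defined configuration) | O=c1oc(C(C(=O)c2ccccc2)c2cccc(OCc3ccccc3)c2C(C)=O)cc(OCc2ccccc2)c1Cc1c(OCc2ccccc2)cc(-c2c(-c3ccccc3)cc(OCc3ccccc3)c3c(OCc4ccccc4)cccc23)oc1=O | intermediate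
30 | 4-(benzyloxy)-6-[(1S,2R)-5-(benzyloxy)-2-hydroxy-4-oxo-2-phenyl-1,2,3,4-tetrahydronaphthalen-1-yl]-3-({4-(benzyloxy)-6-[4,5-bis(benzyloxy)-2-phenylnaphthalen-1-yl]-2-oxo-2H-pyran-3-yl}methyl)-2H-pyran-2-one | O=C1C[C@](O)(c2ccccc2)[C@@H](c2cc(OCc3ccccc3)c(Cc3c(OCc4ccccc4)cc(-c4c(-c5ccccc5)cc(OCc5ccccc5)c5c(OCc6ccccc6)cccc45)oc3=O)c(=O)o2)c2cccc(OCc3ccccc3)c21 | intermediate
31 | wailupemycin H, 6-[(1S,2R)-2,5-dihydroxy-4-oxo-2-phenyl-1,2,3,4-tetrahydronaphthalen-1-yl]-3-{[6-(4,5-dihydroxy-2-phenylnaphthalen-1-yl)-4-hydroxy-2-oxo-2H-pyran-3-yl]methyl}-4-hydroxy-2H-pyran-2-one | O=C1C[C@](O)(c2ccccc2)[C@@H](c2cc(O)c(Cc3c(O)cc(-c4c(-c5ccccc5)cc(O)c5c(O)cccc45)oc3=O)c(=O)o2)c2cccc(O)c21 | target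

## Step count and least certain steps

Total: 21 steps. Longest linear sequence: 15 steps (steps 1–8, then 15–21); the second branch (steps 9–14) joins at step 15.

**Step 15 (key step, new method).**
- What may go wrong: double acylation of the bis-enolate by 14 before proton transfer levels it; conjugate addition to an ynoyl chloride; proton transfer from product to unreacted dianion, which stalls the second acylation; O-acylation; base-induced isomerisation of the skipped alkyne to an allene; intramolecular Michael addition on warming.
- Fallback (known chemistry only): it sets out from 14 and 21 and abandons the glutarate. Each acid chloride is added to two equivalents of the lithium enolate of tert-butyl acetate (THF, −78 °C, Claisen-type C-acylation). This gives tert-butyl 5-[4,5-bis(benzyloxy)-2-phenylnaphthalen-1-yl]-3-oxopent-4-ynoate F1 and tert-butyl 6-[3-(benzyloxy)-2-bromophenyl]-3-oxohex-4-ynoate F3. Gold-catalysed cycloisomerisation with [(Ph3P)AuNTf2] converts them into 6-[4,5-bis(benzyloxy)-2-phenylnaphthalen-1-yl]-4-hydroxy-2H-pyran-2-one F2 and 6-{[3-(benzyloxy)-2-bromophenyl]methyl}-4-hydroxy-2H-pyran-2-one F4. The two pyrones are then joined at C3 by condensation with formaldehyde (Knoevenagel condensation followed by Michael addition, the reaction that forms 3,3′-methylenebis(4-hydroxypyrones)). F4 is used in excess so that F2 is drawn into the mixed dimer, which is separated from the symmetrical dimer of F4. The fallback rejoins the route at 25, at the price of a statistical hetero-coupling.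

**Step 20.**
- What may go wrong: slow enamine formation at the di-ortho-substituted acetyl group; poor facial selectivity at the benzoyl carbonyl; retro-aldol racemisation; dehydration and aromatisation of the aldol.
- Fallback: from 29, ring closure without asymmetric induction (catalytic K2CO3 or pyrrolidine/AcOH) gives 30 together with its enantiomer, ent-penta-O-benzyl wailupemycin H F5. The pair is resolved by preparative chromatography on a chiral stationary phase. F5 can be returned to the base-mediated retro-aldol/aldol equilibrium to regenerate racemate. The fallback comes back at 30.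

**Step 19.**
- What may go wrong: sluggish attack of the stabilised, hindered dienolate on the amide; reaction through oxygen or a ring carbon; premature loss of the enol ether followed by uncontrolled cyclisation.
- Fallback: from 27, the same lithium dienolate is added to benzaldehyde (aldol addition). This gives 4-(benzyloxy)-6-{1-[3-(benzyloxy)-2-(1-ethoxyethenyl)phenyl]-2-hydroxy-2-phenylethyl}-3-({4-(benzyloxy)-6-[4,5-bis(benzyloxy)-2-phenylnaphthalen-1-yl]-2-oxo-2H-pyran-3-yl}methyl)-2H-pyran-2-one F6 as a diastereomer mixture. Oxidation with Dess–Martin periodinane (NaHCO3 buffer) gives 28, and dilute HCl then gives 29, where the route is rejoined.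

**Step 4.**
- What may go wrong: iodination ortho to the hydroxyl (C2) or over-iodination; oxidative coupling of the electron-rich naphthol.
- Fallback: from 9, oxidation with PhI(OAc)2 in MeCN/H2O gives 5-(benzyloxy)-2-phenylnaphthalene-1,4-dione F7. Lithium (trimethylsilyl)acetylide should add to the C1 carbonyl, the one not deactivated by the peri benzyloxy group, to give 8-(benzyloxy)-4-hydroxy-3-phenyl-4-[(trimethylsilyl)ethynyl]naphthalen-1(4H)-one F8. Reductive aromatisation (Zn, AcOH) gives 8-(benzyloxy)-3-phenyl-4-[(trimethylsilyl)ethynyl]naphthalen-1-ol F9. Benzylation (BnBr, K2CO3, DMF) returns to the route at 12, bypassing 10, 11 and the cross-coupling.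

## Further compounds

F1 | step 15 | tert-butyl 5-[4,5-bis(benzyloxy)-2-phenylnaphthalen-1-yl]-3-oxopent-4-ynoate | CC(C)(C)OC(=O)CC(=O)C#Cc1c(-c2ccccc2)cc(OCc2ccccc2)c2c(OCc3ccccc3)cccc12
F2 | step 15 | 6-[4,5-bis(benzyloxy)-2-phenylnaphthalen-1-yl]-4-hydroxy-2H-pyran-2-one | O=c1cc(O)cc(-c2c(-c3ccccc3)cc(OCc3ccccc3)c3c(OCc4ccccc4)cccc23)o1
F3 | step 15 | tert-butyl 6-[3-(benzyloxy)-2-bromophenyl]-3-oxohex-4-ynoate | CC(C)(C)OC(=O)CC(=O)C#CCc1cccc(OCc2ccccc2)c1Br
F4 | step 15 | 6-{[3-(benzyloxy)-2-bromophenyl]methyl}-4-hydroxy-2H-pyran-2-one | O=c1cc(O)cc(Cc2cccc(OCc3ccccc3)c2Br)o1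
F5 | step 20 | ent-penta-O-benzyl wailupemycin H, the (3S,4R) enantiomer of 30 (tetralone numbering) | O=C1C[C@@](O)(c2ccccc2)[C@H](c2cc(OCc3ccccc3)c(Cc3c(OCc4ccccc4)cc(-c4c(-c5ccccc5)cc(OCc5ccccc5)c5c(OCc6ccccc6)cccc45)oc3=O)c(=O)o2)c2cccc(OCc3ccccc3)c21
F6 | step 19 | 4-(benzyloxy)-6-{1-[3-(benzyloxy)-2-(1-ethoxyethenyl)phenyl]-2-hydroxy-2-phenylethyl}-3-({4-(benzyloxy)-6-[4,5-bis(benzyloxy)-2-phenylnaphthalen-1-yl]-2-oxo-2H-pyran-3-yl}methyl)-2H-pyran-2-one (diastereomer mixture) | O=c1oc(C(C(O)c2ccccc2)c2cccc(OCc3ccccc3)c2C(=C)OCC)cc(OCc2ccccc2)c1Cc1c(OCc2ccccc2)cc(-c2c(-c3ccccc3)cc(OCc3ccccc3)c3c(OCc4ccccc4)cccc23)oc1=O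
F7 | step 4 | 5-(benzyloxy)-2-phenylnaphthalene-1,4-dione | O=C1C=C(c2ccccc2)C(=O)c2cccc(OCc3ccccc3)c12
F8 | step 4 | 8-(benzyloxy)-4-hydroxy-3-phenyl-4-[(trimethylsilyl)ethynyl]naphthalen-1(4H)-one (racemic) | O=C1C=C(c2ccccc2)C(O)(C#C[Si](C)(C)C)c2cccc(OCc3ccccc3)c12
F9 | step 4 | 8-(benzyloxy)-3-phenyl-4-[(trimethylsilyl)ethynyl]naphthalen-1-ol | Oc1cc(-c2ccccc2)c(C#C[Si](C)(C)C)c2cccc(OCc3ccccc3)c12
A1 | alternative 1 | 6-[(1S,2R)-2,5-dihydroxy-4-oxo-2-phenyl-1,2,3,4-tetrahydronaphthalen-1-yl]-4-hydroxy-2H-pyran-2-one | O=C1C[C@](O)(c2ccccc2)[C@@H](c2cc(O)cc(=O)o2)c2cccc(O)c21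
A2 | alternative 1 | 6-(4,5-dihydroxy-2-phenylnaphthalen-1-yl)-4-hydroxy-2H-pyran-2-one | O=c1cc(O)cc(-c2c(-c3ccccc3)cc(O)c3c(O)cccc23)o1
A3 | alternative 2 | 4-(benzyloxy)-6-[(1R,2R)-5-(benzyloxy)-4-oxo-2-phenyl-2-[(triethylsilyl)oxy]-1,2,3,4-tetrahydronaphthalen-1-yl]-2H-pyran-2-one (same spatial arrangement as 31) | O=C1C[C@](O[Si](CC)(CC)CC)(c2ccccc2)[C@@H](c2cc(OCc3ccccc3)cc(=O)o2)c2cccc(OCc3ccccc3)c21
A4 | alternative 2 | methyl (3S)-4-[4-(benzyloxy)-2-oxo-2H-pyran-6-yl]-3-phenyl-3-[(triethylsilyl)oxy]butanoate | COC(=O)C[C@](O[Si](CC)(CC)CC)(c1ccccc1)Cc1cc(OCc2ccccc2)cc(=O)o1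
A5 | alternative 3 | (1S,2R)-5-(benzyloxy)-2-[(4-methoxyphenyl)methoxy]-2-phenyl-1,2-dihydronaphthalene-1-carboxylic acid | C1=C[C@](OCc2ccc(OC)cc2)(c2ccccc2)[C@@H](C(O)=O)c2cccc(OCc3ccccc3)c12
A6 | alternative 3 | (1S)-8-(benzyloxy)-1-{(E)-2-[(4-methoxyphenyl)methoxy]-2-phenylethenyl}-1,4-dihydro-3H-2-benzopyran-3-one | O=C1Cc2cccc(OCc3ccccc3)c2[C@H](/C=C(/OCc2ccc(OC)cc2)c2ccccc2)O1
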